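**Strategy.** Everything rests on cutting the two acetyl–oxygen bonds at O3 and O5, which reduces the target to a stereorandom 1-aryloctane-3,5-diol with the phenol masked as a benzyl ether. The feature exploited is the acyclic syn-1,3-dioxygenated C3–C4–C5 unit, in which C5 bears a short propyl arm (C6–C8) while C3 lies between two long arms. The guaiacyl ring is a spectator and no ring is formed. In one pot, ruthenium-catalysed epimerisation of both carbinols, lipase acetylation at O5 and syn-selective O5-to-O3 acetyl transfer should funnel all four diol stereoisomers into the (3S,5R)-diacetate. The diol arises from zingerone and butanal by aldol addition and borohydride reduction.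

Key step: step 4

Remark on the chemistry: the chain is numbered from benzylic C1 to methyl C8. At both C3 and C5 the CIP ranking is O > C4 > outer chain > H, so the 3S,5R pair read from the target SMILES is the syn (meso-like) arrangement.

Assumption: the Burkholderia lipase is taken to follow the usual empirical size rule for secondary alcohols, with propyl as the smaller group. This would be confirmed on a small run before material is committed.

Step 1
Reactants: 1 zingerone, 4-(4-hydroxy-3-methoxyphenyl)butan-2-one; 2 benzyl bromide
Product: 3 4-(4-benzyloxy-3-methoxyphenyl)butan-2-one (O-benzylzingerone)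
Conditions: BnBr (1.1 equiv), K2CO3 (1.5 equiv), DMF, rt
Reagents that add atoms: benzyl bromide (2), BrCc1ccccc1
Why: Williamson ether synthesis in which carbonate is basic enough for the phenol but not for the ketone α-positions and the primary benzylic bromide undergoes SN2 O-alkylation, the benzyl group then keeping the acidic phenol from quenching the enolate in step 2 and from protonating the ruthenium alkoxide or being acetylated in step 4.

Step 2
Reactants: 3 O-benzylzingerone; 4 butanal
Product: 7 rac-1-(4-benzyloxy-3-methoxyphenyl)-5-hydroxyoctan-3-one, via lithium enolate 5 (not isolated), via lithium aldolate 6 (not isolated)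
Conditions: LDA (1.1 equiv), THF, −78 °C, slow addition of 3; then 4 (1.2 equiv), −78 °C; AcOH/THF quench at −78 °C
Reagents that add atoms: butanal (4), CCCC=O
Why: Directed crossed aldol addition, in which slow addition of 3 to a slight excess of LDA at −78 °C removes a proton irreversibly from the less hindered methyl group, the preformed enolate 5 adds to the aldehyde 4 faster than it exchanges protons, the cold acetic acid quench of 6 forestalls retro-aldol and dehydration, and the new C5 centre is deliberately left racemic because step 4 resets it.

Step 3
Reactants: 7 rac-1-(4-benzyloxy-3-methoxyphenyl)-5-hydroxyoctan-3-one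
Product: 8 1-(4-benzyloxy-3-methoxyphenyl)octane-3,5-diol (all four stereoisomers)
Conditions: NaBH4 (1.0 equiv), MeOH, 0 °C
Reagents that add atoms: none
Why: Sodium borohydride reduction of the C3 ketone leaves the aryl ethers untouched, and the lack of 1,3-induction is harmless because both carbinol centres are re-equilibrated and then fixed in step 4.

Step 4
Reactants: 8 1-(4-benzyloxy-3-methoxyphenyl)octane-3,5-diol (all four stereoisomers); 9 isopropenyl acetate
Product: 12 (3S,5R)-1-(4-benzyloxy-3-methoxyphenyl)octane-3,5-diyl diacetate, via syn 5-monoacetate 10 (not isolated), via syn 3-monoacetate 11 (not isolated)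
Conditions: (η5-C5Ph5)Ru(CO)2Cl (5 mol %), t-BuOK (5 mol %), immobilised Burkholderia cepacia lipase, 9 (4 equiv), Na2CO3 (1 equiv), dry toluene, 70 °C, Ar
Reagents that add atoms: isopropenyl acetate (9), CC(=C)OC(C)=O
Why: The tert-butoxide-activated ruthenium complex binds each free carbinol as an alkoxide and scrambles C3 and C5 by reversible β-hydride elimination and re-addition while the carbonyl stage stays on the metal, which should keep the dehydration-prone β-hydroxy ketone stage from escaping and leave the acetone released by the donor innocent. The lipase transfers acetyl from 9 only to a (5R)-hydroxyl, giving 10 in ruthenium-mediated equilibrium with its C3 epimer; the syn isomer 10 hands the acetyl group from O5 to O3 through a chair-like six-membered transition structure with both chain arms equatorial, much faster than the anti isomer can, and the freed (5R)-hydroxyl of 11 is acetylated a second time to give 12. This is the known dynamic kinetic asymmetric transformation of unsymmetrical acyclic 1,3-diols into syn-1,3-diacetates (lipase/ruthenium dynamic kinetic resolution coupled to 1,3-acyl migration); two O–acyl bonds are made and no ring is closed. C5 (R) is set by the enzyme (propyl C6–C8 in the medium pocket, the C4 side in the large pocket), C3 (S) is set relative to C5 by the syn preference of the acyl shift, and esterified centres can no longer be dehydrogenated, so 12 is the sink. The step needs site selectivity for O5 over O3, secured because C3 is flanked by the arylethyl arm and the C4–C8 arm, neither of which fits the medium pocket, and it needs enantioselection at C5, which is read twice, so that a single misreading should end in a chromatographically separable anti-diacetate and only a double one in the enantiomer. A Burkholderia lipase is preferred to Candida antarctica lipase B because its alcohol pocket tolerates three-carbon medium groups, propyl being larger than the methyl group of the usual substrates.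

Step 5
Reactants: 12 (3S,5R)-1-(4-benzyloxy-3-methoxyphenyl)octane-3,5-diyl diacetate
Product: 13 (3S,5R)-1-(4-hydroxy-3-methoxyphenyl)octane-3,5-diyl diacetate (target)
Conditions: H2 (1 atm), 10% Pd/C, EtOAc, rt
Reagents that add atoms: none
Why: Catalytic hydrogenolysis (O-debenzylation) cleaves only the benzylic C–O bond of the aryl benzyl ether, since both acetoxy groups sit on non-benzylic, non-allylic secondary carbons and the neutral aprotic medium offers no path for acetyl transfer to the freed phenol or for epimerisation at C3 and C5.

**Compound list**

1 | zingerone, 4-(4-hydroxy-3-methoxyphenyl)butan-2-one | CC(=O)CCc1ccc(O)c(OC)c1 | starting material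
2 | benzyl bromide | BrCc1ccccc1 | starting material
3 | 4-(4-benzyloxy-3-methoxyphenyl)butan-2-one | CC(=O)CCc1ccc(OCc2ccccc2)c(OC)c1 | intermediate
4 | butanal | CCCC=O | starting material
5 | lithium 4-(4-benzyloxy-3-methoxyphenyl)but-1-en-2-olate (kinetic enolate, not isolated) | C=C(O[Li])CCc1ccc(OCc2ccccc2)c(OC)c1 | intermediate
6 | lithium alkoxide of aldol 7 (racemic, not isolated) | CCCC(O[Li])CC(=O)CCc1ccc(OCc2ccccc2)c(OC)c1 | intermediate
7 | rac-1-(4-benzyloxy-3-methoxyphenyl)-5-hydroxyoctan-3-one | CCCC(O)CC(=O)CCc1ccc(OCc2ccccc2)c(OC)c1 | intermediate
8 | 1-(4-benzyloxy-3-methoxyphenyl)octane-3,5-diol, all four stereoisomers | CCCC(O)CC(O)CCc1ccc(OCc2ccccc2)c(OC)c1 | intermediate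
9 | isopropenyl acetate | CC(=C)OC(C)=O | starting material
10 | (3S,5R)-5-acetoxy-1-(4-benzyloxy-3-methoxyphenyl)octan-3-ol (syn, not isolated) | CCC[C@H](C[C@H](CCc1ccc(OCc2ccccc2)c(OC)c1)O)OC(C)=O | intermediate
11 | (3S,5R)-3-acetoxy-1-(4-benzyloxy-3-methoxyphenyl)octan-5-ol (syn, not isolated) | CCC[C@H](C[C@H](CCc1ccc(OCc2ccccc2)c(OC)c1)OC(C)=O)O | intermediate
12 | (3S,5R)-1-(4-benzyloxy-3-methoxyphenyl)octane-3,5-diyl diacetate | CCC[C@H](C[C@H](CCc1ccc(OCc2ccccc2)c(OC)c1)OC(C)=O)OC(C)=O | intermediate
13 | (3S,5R)-1-(4-hydroxy-3-methoxyphenyl)octane-3,5-diyl diacetate | CCC[C@H](C[C@H](CCc1ccc(O)c(OC)c1)OC(C)=O)OC(C)=O | target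

Total step count: 5. Longest linear sequence: 5.

**Steps most likely to fail**

1. **Step 4.**
   - What may go wrong: enzymatic acetylation at the propyl-bearing carbinol may be slow or poorly enantiodiscriminating. Net oxidation and dehydration at the ruthenium centre, or leakage through the slower anti acyl shift, could then compete with the productive funnel.
   - Fallback: it sets out from 7 and comes back at 12, using catalytic asymmetric C–B bond formation and substrate-controlled reduction instead of enzyme reading.
   - Acid-catalysed dehydration of 7 (cat. p-TsOH, toluene, reflux) would give the enone (E)-1-(4-benzyloxy-3-methoxyphenyl)oct-4-en-3-one F1.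
   - Copper(I)-catalysed enantioselective conjugate borylation follows (CuCl, NaOt-Bu, a Josiphos-type ferrocenyl diphosphine, B2pin2, MeOH, THF, rt). The ligand antipode is chosen on an analytical run to place boron on the face that leads to 5R. This would give the β-boryl ketone (5R)-1-(4-benzyloxy-3-methoxyphenyl)-5-(4,4,5,5-tetramethyl-1,3,2-dioxaborolan-2-yl)octan-3-one F2.
   - Stereoretentive oxidation (NaBO3·4H2O, THF/H2O) would give the aldol (5R)-1-(4-benzyloxy-3-methoxyphenyl)-5-hydroxyoctan-3-one F3.
   - Narasaka–Prasad reduction (Et2BOMe, NaBH4, THF/MeOH, −78 °C) would set C3 syn to C5 and give the diol (3S,5R)-1-(4-benzyloxy-3-methoxyphenyl)octane-3,5-diol F4.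
   - Acetylation (Ac2O, pyridine, DMAP) would deliver 12.

2. **Step 2.**
   - What may go wrong: the enolate may equilibrate to the internal regioisomer, proton transfer from butanal may lead to its self-condensation, and the aldol may suffer retro-aldol or dehydration during work-up.
   - Fallback: it sets out from 3 and comes back at 8, replacing the aldol by acylation and bypassing 7.
   - Claisen condensation of 3 with ethyl butanoate (NaH, THF, reflux) is driven to the methyl terminus by formation of the less substituted diketonate. It would give the diketone 1-(4-benzyloxy-3-methoxyphenyl)octane-3,5-dione F5.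
   - Excess NaBH4 in MeOH would then reduce both carbonyl groups to the stereorandom diol 8.

3. **Step 5.**
   - What may go wrong: hydrogenolysis may stall through poisoning of palladium by metal or protein residues carried over from step 4, or the acetyl groups may scramble onto the liberated phenol on prolonged exposure.
   - Fallback: it sets out from 12 and comes back at 13 without any new compound.
   - The cleavage is non-reductive and Lewis-acid mediated, using BCl3 with pentamethylbenzene as a non-basic benzyl cation scavenger (CH2Cl2, −78 °C, cold methanolic quench). At this temperature the alkyl acetates and the aryl methyl ether should stay intact.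

**Further compounds**

F1 | step 4 | (E)-1-(4-benzyloxy-3-methoxyphenyl)oct-4-en-3-one | CCC/C=C/C(=O)CCc1ccc(OCc2ccccc2)c(OC)c1
F2 | step 4 | (5R)-1-(4-benzyloxy-3-methoxyphenyl)-5-(4,4,5,5-tetramethyl-1,3,2-dioxaborolan-2-yl)octan-3-one | CCC[C@@H](B1OC(C)(C)C(C)(C)O1)CC(=O)CCc1ccc(OCc2ccccc2)c(OC)c1
F3 | step 4 | (5R)-1-(4-benzyloxy-3-methoxyphenyl)-5-hydroxyoctan-3-one | CCC[C@@H](O)CC(=O)CCc1ccc(OCc2ccccc2)c(OC)c1
F4 | step 4 | (3S,5R)-1-(4-benzyloxy-3-methoxyphenyl)octane-3,5-diol | CCC[C@H](C[C@H](CCc1ccc(OCc2ccccc2)c(OC)c1)O)O
F5 | step 2 | 1-(4-benzyloxy-3-methoxyphenyl)octane-3,5-dione | CCCC(=O)CC(=O)CCc1ccc(OCc2ccccc2)c(OC)c1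
F0 | step 5 | none | none
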